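## Retrosynthetic overview

1. The target is cut at the C11=C12 and C11'=C12' double bonds (two Wittig reactions). This gives the C10 dialdehyde 21 and two C15 phosphonium salts: diol salt 20 and its ring C3-O-sulfate 24, made from 20 in one step.
2. Salt 20 comes from enol triflate 15 and dienylstannane 17 (Stille coupling at C6–C7). The C5=C6 ring alkene of 15 is traded for a C6 ketone with a temporary stereocentre at C5 (ketone 12).
3. The only ring-forming event is a trans-selective pinacol cyclisation of the acyclic keto-dialdehyde 10. It forms the C2–C3 bond, and its product serves for both end rings.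
4. The feature that allows this: in each cyclohexene end ring, C2 and C3 are adjacent carbinol carbons (trans-diol), so each can be an aldehyde carbon. C2 is flanked by the quaternary gem-dimethyl carbon C1, and C3 by the C4 methylene.
5. Dialdehyde 10 comes from double ozonolysis of dienone 8, made from a prenyl Grignard reagent and a Weinreb amide whose single stereocentre (the future C5) is set by an Evans allylation.

Key step: step 5

Carotenoid numbering is used for ring positions: C1 gem-dimethyl, C2 and C3 carbinols, C4 methylene, C5 methyl-bearing and C6 chain-bearing carbons.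

Assumption: the target is drawn as the free hydrogen sulfate, so the sulfate monoester is carried as an inner salt and as its sodium salt and is protonated only in the last work-up; compounds 1, 2, 6, 16 and 21 are taken as commercial.

## Route

Step 1
Reactants: 1 (R)-4-benzyl-3-propionyloxazolidin-2-one; 2 allyl iodide
Product: 4 (R)-4-benzyl-3-[(S)-2-methylpent-4-enoyl]oxazolidin-2-one, via sodium Z-enolate 3 (not isolated)
Conditions: NaN(SiMe3)2, THF, −78 °C; then 2, −78 → −45 °C
Reagents that add atoms: none
Why: Evans asymmetric alkylation, in which the chelated Z-enolate is attacked by allyl iodide on the face opposite the benzyl group, which should set the (S) centre that becomes the temporary C5 stereocentre.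

Step 2
Reactants: 4 (R)-4-benzyl-3-[(S)-2-methylpent-4-enoyl]oxazolidin-2-one
Product: 5 (S)-N-methoxy-N,2-dimethylpent-4-enamide
Conditions: MeNH(OMe)·HCl, AlMe3, CH2Cl2, −10 °C → rt; aqueous HCl work-up
Reagents that add atoms: N,O-dimethylhydroxylamine hydrochloride, CNOC.Cl
Why: Aluminium-amide aminolysis of the exocyclic imide carbonyl (Weinreb amide formation) should release the auxiliary without touching the α-stereocentre, since no enolisation is involved.

Step 3
Reactants: 5 (S)-N-methoxy-N,2-dimethylpent-4-enamide; 6 prenylmagnesium chloride (3-methylbut-2-en-1-ylmagnesium chloride)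
Product: 8 (S)-3,3,5-trimethylocta-1,7-dien-4-one, via magnesium chelate 7 (not isolated)
Conditions: THF, −78 → 0 °C; aqueous NH4Cl
Reagents that add atoms: none
Why: Weinreb ketone synthesis with an allylic Grignard reagent, which reacts through its γ-carbon in a six-membered SE2' transition state and so should build the quaternary C1 with its vinyl group; the stable N,O-chelate 7 stops over-addition, and the low temperature protects the α-stereocentre.

Step 4
Reactants: 8 (S)-3,3,5-trimethylocta-1,7-dien-4-one
Product: 10 (S)-2,2,4-trimethyl-3-oxohexanedial, via bis-ozonide 9 (not isolated)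
Conditions: O3, CH2Cl2, −78 °C; then PPh3, −78 °C → rt; used at once without base contact
Reagents that add atoms: ozone, [O-][O+]=O
Why: Ozonolysis with reductive work-up should cleave both terminal vinyl groups to the two aldehydes (the future C2 and C3) under neutral conditions that leave the ketone and the epimerisable C5 centre untouched.

Step 5
Reactants: 10 (S)-2,2,4-trimethyl-3-oxohexanedial
Product: 12 (3R,4R,6S)-3,4-dihydroxy-2,2,6-trimethylcyclohexan-1-one, via titanium diolate 11 (not isolated)
Conditions: Cp2TiPh (2.3 equiv, made in THF from Cp2TiCl2 and i-PrMgCl, then PhMgBr, −78 °C); slow addition of 10 at high dilution, THF, −78 → −20 °C; then 1 M HCl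
Reagents that add atoms: none
Why: Each aldehyde of 10 should accept one electron from Cp2TiPh (trivalent titanium) to give a titanoxy ketyl radical, and the two ketyls (or the C3 ketyl and the titanium-bound C2 carbonyl) join at C2–C3 to give the bis-titanium diolate 11, which is hydrolysed on work-up. The closest known reaction is the Cp2TiPh-promoted, trans-selective intramolecular pinacol coupling of aliphatic 1,6-dials. The six-membered carbocycle closes by radical C–C coupling between the two former aldehyde carbons (formally a 6-exo attack of the C3 ketyl on the C2 carbonyl) through a chair-like transition state. The trans relation of C2–O and C3–O should follow from the two bulky, non-bridged Cp2Ti(Ph)O groups, which cannot share one metal and take the diequatorial positions; the absolute sense should follow from the auxiliary-set C5 methyl, which stays equatorial because an axial C5 methyl or an axial C3–O group would be syn-diaxial to the axial C1 methyl, so that C5 (S) relays to C2 (R) and C3 (R). The step needs aldehyde-over-ketone chemoselectivity, which the C6 ketone (flanked by quaternary C1 and tertiary C5) should provide, and cyclisation over oligomerisation, which slow addition at high dilution and the gem-dimethyl effect of C1 should secure. Both end rings of the target are later made from this one product, so all four stereocentres of 27 are set here.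

Step 6
Reactants: 12 (3R,4R,6S)-3,4-dihydroxy-2,2,6-trimethylcyclohexan-1-one
Product: 13 (3R,4R,6S)-2,2,6-trimethyl-3,4-bis(triethylsilyloxy)cyclohexan-1-one
Conditions: TESOTf (2.5 equiv), 2,6-lutidine, CH2Cl2, −78 → 0 °C
Reagents that add atoms: triethylsilyl trifluoromethanesulfonate, CC[Si](CC)(CC)OS(=O)(=O)C(F)(F)F
Why: Silyl triflate silylation should cap both secondary hydroxyls, including the neopentyl-type C2–OH, which masks the β-hydroxy ketone against retro-aldol cleavage in the basic step that follows.

Step 7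
Reactants: 13 (3R,4R,6S)-2,2,6-trimethyl-3,4-bis(triethylsilyloxy)cyclohexan-1-one
Product: 15 (4R,5R)-2,6,6-trimethyl-4,5-bis(triethylsilyloxy)cyclohex-1-en-1-yl trifluoromethanesulfonate, via potassium enolate 14 (not isolated)
Conditions: KN(SiMe3)2, THF, −78 → −40 °C; then PhNTf2, −78 → 0 °C; aqueous NH4Cl
Reagents that add atoms: N-phenylbis(trifluoromethanesulfonimide), O=S(=O)(N(c1ccccc1)S(=O)(=O)C(F)(F)F)C(F)(F)F
Why: Enol triflate formation is regiospecific because only C5 carries an α-hydrogen (C1 is quaternary), so O-triflation of enolate 14 should give the tetrasubstituted C5=C6 alkene, erasing the temporary C5 centre on purpose; the carbon next to the enolate carbon (C4) is a methylene without a leaving group, so no β-elimination is possible.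

Step 8
Reactants: 16 (E)-3-methylpent-2-en-4-yn-1-ol
Product: 17 (2E,4E)-3-methyl-5-(tributylstannyl)penta-2,4-dien-1-ol
Conditions: Bu3SnH, PdCl2(PPh3)2 (2 mol%), THF, 0 °C → rt; chromatographic removal of the internal regioisomer
Reagents that add atoms: tributyltin hydride, CCCC[SnH](CCCC)CCCC
Why: Palladium-catalysed hydrostannylation of the terminal alkyne is a syn addition that places tin on the terminal carbon, which should give the E-vinylstannane with the existing E-alkene unchanged.

Step 9
Reactants: 15 (4R,5R)-2,6,6-trimethyl-4,5-bis(triethylsilyloxy)cyclohex-1-en-1-yl trifluoromethanesulfonate; 17 (2E,4E)-3-methyl-5-(tributylstannyl)penta-2,4-dien-1-ol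
Product: 18 (2E,4E)-5-[(4R,5R)-2,6,6-trimethyl-4,5-bis(triethylsilyloxy)cyclohex-1-en-1-yl]-3-methylpenta-2,4-dien-1-ol
Conditions: Pd2(dba)3 (5 mol%), AsPh3 (40 mol%), CuI (10 mol%), NMP, 50 °C
Reagents that add atoms: none
Why: Stille coupling of a vinyl triflate with an alkenylstannane proceeds with retention at both partners, so it should form the C6–C7 bond and the all-E triene; the weakly donating arsine ligand in a polar solvent is the usual remedy for the slow transmetalation of 2,6,6-trimethylcyclohexenyl triflates.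

Step 10
Reactants: 18 (2E,4E)-5-[(4R,5R)-2,6,6-trimethyl-4,5-bis(triethylsilyloxy)cyclohex-1-en-1-yl]-3-methylpenta-2,4-dien-1-ol
Product: 20 [(2E,4E)-5-[(4R,5R)-4,5-dihydroxy-2,6,6-trimethylcyclohex-1-en-1-yl]-3-methylpenta-2,4-dien-1-yl]triphenylphosphonium bromide, via triol 19 (not isolated)
Conditions: PPh3·HBr (1.2 equiv), MeOH, 0 °C → rt; precipitation from EtOAc
Reagents that add atoms: triphenylphosphine hydrobromide, Br.c1ccc(cc1)P(c1ccccc1)c1ccccc1
Why: Acidic methanol should first cleave both triethylsilyl ethers, and the primary dienylic alcohol of 19 then ionises to a delocalised cation that triphenylphosphine traps at the primary terminus (SN1-type phosphonium salt formation, the standard entry to C15 Wittig salts); the ring carbinols cannot ionise under these conditions.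

Step 11
Reactants: 20 the C15 diol phosphonium bromide; 21 (2E,4E,6E)-2,7-dimethylocta-2,4,6-trienedial (3 equiv)
Product: 23 (2E,4E,6E,8E,10E,12E)-13-[(4R,5R)-4,5-dihydroxy-2,6,6-trimethylcyclohex-1-en-1-yl]-2,7,11-trimethyltrideca-2,4,6,8,10,12-hexaenal, via ylide 22 (not isolated)
Conditions: NaOMe (1.05 equiv, slow addition), MeOH/CH2Cl2, 0 °C → rt; then reflux in EtOH (Z → E equilibration); chromatography to recover excess 21
Reagents that add atoms: none
Why: Wittig olefination of one aldehyde of the symmetrical dial by the semi-stabilised allylic ylide, where the excess of 21 should suppress double olefination, the free diol is tolerated, and the Z/E mixture at the new double bond should be brought to the favoured all-E polyene by heating.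

Step 12
Reactants: 20 the C15 diol phosphonium bromide (second portion)
Product: 24 [(2E,4E)-5-[(4R,5R)-5-hydroxy-2,6,6-trimethyl-4-(sulfonatooxy)cyclohex-1-en-1-yl]-3-methylpenta-2,4-dien-1-yl]triphenylphosphonium inner salt (the ring C3-O-sulfate of 20)
Conditions: SO3·pyridine (1.05 equiv), pyridine, 0 °C → rt; precipitation with Et2O, reverse-phase chromatography
Reagents that add atoms: sulfur trioxide–pyridine complex, [O-]S(=O)(=O)[n+]1ccccc1
Why: O-Sulfation with the sulfur trioxide–pyridine complex should take the unhindered equatorial C3–OH in preference to the C2–OH, which is shielded by the adjacent gem-dimethyl carbon C1; pyridine is too weak a base to form the ylide, and the phosphonium centre and the triene are inert to this reagent, so the robust salt, not a light-sensitive polyene, carries the selectivity question.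

Step 13
Reactants: 23 the C25 dihydroxy aldehyde (1.2 equiv); 24 the sulfated C15 phosphonium inner salt
Product: 27 (2R,3R,2'R,3'R)-β,β-carotene-2,3,2',3'-tetrol 3-(hydrogen sulfate) (the target), via sulfated ylide 25 (not isolated), via sodium salt 26 (not isolated)
Conditions: NaOMe (1.05 equiv), MeOH/CH2Cl2, 0 °C → rt; reflux in EtOH (Z → E equilibration); Et2O wash to remove excess 23 and Ph3PO; then cold 0.05 M HCl (1 equiv), rapid extraction into n-BuOH, dark, argon
Reagents that add atoms: none
Why: Wittig olefination of the C25 aldehyde by the sulfate-bearing ylide 25 should close the C40 chain (the sulfate monoester anion and the free hydroxyls are inert to methoxide), thermal equilibration should give the all-E nonaene as sodium salt 26, which is the only sulfated species present because 24 is the limiting partner, and brief cold protonation gives the acid form as drawn; the four stereocentres are untouched.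

## Compound list

1 | (R)-4-benzyl-3-propionyloxazolidin-2-one | CCC(=O)N1[C@H](Cc2ccccc2)COC1=O | starting material
2 | allyl iodide | C=CCI | starting material
3 | sodium Z-enolate of 1 | C/C=C(\[O-])N1[C@H](Cc2ccccc2)COC1=O.[Na+] | intermediate
4 | (R)-4-benzyl-3-[(S)-2-methylpent-4-enoyl]oxazolidin-2-one | C=CC[C@H](C)C(=O)N1[C@H](Cc2ccccc2)COC1=O | intermediate
5 | (S)-N-methoxy-N,2-dimethylpent-4-enamide | C=CC[C@H](C)C(=O)N(C)OC | intermediate
6 | prenylmagnesium chloride | CC(C)=CC[Mg]Cl | starting material
7 | chloromagnesium alkoxide of the tetrahedral adduct of 5 and 6 (new carbinol centre undefined) | C=CC[C@H](C)C(O[Mg]Cl)(N(C)OC)C(C)(C)C=C | intermediate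
8 | (S)-3,3,5-trimethylocta-1,7-dien-4-one | C=CC[C@H](C)C(=O)C(C)(C)C=C | intermediate
9 | bis(1,2,4-trioxolane) of 8 (ozonide carbons as mixtures) | C1(OCOO1)C[C@H](C)C(=O)C(C)(C)C1OCOO1 | intermediate
10 | (S)-2,2,4-trimethyl-3-oxohexanedial | O=CC[C@H](C)C(=O)C(C)(C)C=O | intermediate
11 | bis[phenylbis(cyclopentadienyl)titanium] diolate of 12 (tetravalent titanium) | C[C@H]1C[C@@H](O[Ti](C2C=CC=C2)(C2C=CC=C2)c2ccccc2)[C@H](O[Ti](C2C=CC=C2)(C2C=CC=C2)c2ccccc2)C(C)(C)C1=O | intermediate
12 | (3R,4R,6S)-3,4-dihydroxy-2,2,6-trimethylcyclohexan-1-one | C[C@H]1C[C@@H](O)[C@H](O)C(C)(C)C1=O | intermediate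
13 | (3R,4R,6S)-2,2,6-trimethyl-3,4-bis(triethylsilyloxy)cyclohexan-1-one | C[C@H]1C[C@@H](O[Si](CC)(CC)CC)[C@H](O[Si](CC)(CC)CC)C(C)(C)C1=O | intermediate
14 | potassium enolate of 13 | CC1=C([O-])C(C)(C)[C@@H](O[Si](CC)(CC)CC)[C@H](O[Si](CC)(CC)CC)C1.[K+] | intermediate
15 | (4R,5R)-2,6,6-trimethyl-4,5-bis(triethylsilyloxy)cyclohex-1-en-1-yl trifluoromethanesulfonate | CC1=C(OS(=O)(=O)C(F)(F)F)C(C)(C)[C@@H](O[Si](CC)(CC)CC)[C@H](O[Si](CC)(CC)CC)C1 | intermediate
16 | (E)-3-methylpent-2-en-4-yn-1-ol | C#C/C(C)=C/CO | starting material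
17 | (2E,4E)-3-methyl-5-(tributylstannyl)penta-2,4-dien-1-ol | CCCC[Sn](CCCC)(CCCC)/C=C/C(C)=C/CO | intermediate
18 | (2E,4E)-5-[(4R,5R)-2,6,6-trimethyl-4,5-bis(triethylsilyloxy)cyclohex-1-en-1-yl]-3-methylpenta-2,4-dien-1-ol | CC1=C(/C=C/C(C)=C/CO)C(C)(C)[C@@H](O[Si](CC)(CC)CC)[C@H](O[Si](CC)(CC)CC)C1 | intermediate
19 | (2E,4E)-5-[(4R,5R)-4,5-dihydroxy-2,6,6-trimethylcyclohex-1-en-1-yl]-3-methylpenta-2,4-dien-1-ol | CC1=C(/C=C/C(C)=C/CO)C(C)(C)[C@@H](O)[C@H](O)C1 | intermediate
20 | [(2E,4E)-5-[(4R,5R)-4,5-dihydroxy-2,6,6-trimethylcyclohex-1-en-1-yl]-3-methylpenta-2,4-dien-1-yl]triphenylphosphonium bromide | CC1=C(/C=C/C(C)=C/C[P+](c2ccccc2)(c2ccccc2)c2ccccc2)C(C)(C)[C@@H](O)[C@H](O)C1.[Br-] | intermediate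
21 | (2E,4E,6E)-2,7-dimethylocta-2,4,6-trienedial | O=C/C(C)=C/C=C/C=C(C)/C=O | starting material
22 | ylide of 20 | CC1=C(/C=C/C(C)=C/C=P(c2ccccc2)(c2ccccc2)c2ccccc2)C(C)(C)[C@@H](O)[C@H](O)C1 | intermediate
23 | (2E,4E,6E,8E,10E,12E)-13-[(4R,5R)-4,5-dihydroxy-2,6,6-trimethylcyclohex-1-en-1-yl]-2,7,11-trimethyltrideca-2,4,6,8,10,12-hexaenal | CC1=C(/C=C/C(C)=C/C=C/C(C)=C/C=C/C=C(C)/C=O)C(C)(C)[C@@H](O)[C@H](O)C1 | intermediate
24 | [(2E,4E)-5-[(4R,5R)-5-hydroxy-2,6,6-trimethyl-4-(sulfonatooxy)cyclohex-1-en-1-yl]-3-methylpenta-2,4-dien-1-yl]triphenylphosphonium inner salt | CC1=C(/C=C/C(C)=C/C[P+](c2ccccc2)(c2ccccc2)c2ccccc2)C(C)(C)[C@@H](O)[C@H](OS(=O)(=O)[O-])C1 | intermediate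
25 | ylide of 24 as its sodium sulfate salt | CC1=C(/C=C/C(C)=C/C=P(c2ccccc2)(c2ccccc2)c2ccccc2)C(C)(C)[C@@H](O)[C@H](OS(=O)(=O)[O-])C1.[Na+] | intermediate
26 | sodium salt of 27 | CC1=C(/C=C/C(C)=C/C=C/C(C)=C/C=C/C=C(C)/C=C/C=C(C)/C=C/C2=C(C)C[C@@H](OS(=O)(=O)[O-])[C@H](O)C2(C)C)C(C)(C)[C@@H](O)[C@H](O)C1.[Na+] | intermediate
27 | (2R,3R,2'R,3'R)-β,β-carotene-2,3,2',3'-tetrol 3-(hydrogen sulfate) | CC1=C(/C=C/C(C)=C/C=C/C(C)=C/C=C/C=C(C)/C=C/C=C(C)/C=C/C2=C(C)C[C@@H](OS(=O)(=O)O)[C@H](O)C2(C)C)C(C)(C)[C@@H](O)[C@H](O)C1 | target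

## Step count

Total step count: 13.
Longest linear sequence: 11 steps (steps 1–7, 9 and 10, then 11 or 12, then 13; step 8 is a one-step branch).

## Steps most likely to fail, with fallbacks

**Step 5 (pinacol cyclisation).** The closure may lose its trans preference by passing through a chelated, cis-diol-forming transition state, or it may stall at the hindered neopentyl aldehyde. The fallback sets out from 10 and comes back at 13. Dialdehyde 10 would be cyclised with SmI2 (THF, t-BuOH, −78 °C), whose chelated ketyl–aldehyde coupling should give the cis-diol (3S,4R,6S)-3,4-dihydroxy-2,2,6-trimethylcyclohexan-1-one F1. In F1 the carotenoid C3–OH is still equatorial and correctly configured, and only the C2–OH is axial. Selective silylation of the equatorial C3–OH (TESCl, imidazole, CH2Cl2, −20 °C) would give (3S,4R,6S)-3-hydroxy-2,2,6-trimethyl-4-(triethylsilyloxy)cyclohexan-1-one F2. Dess–Martin oxidation of the axial C2–OH would give (4R,6S)-2,2,6-trimethyl-4-(triethylsilyloxy)cyclohexane-1,3-dione F3, which cannot enolise between its two carbonyls. NaBH4 (MeOH, −78 °C) should reduce the more electrophilic α-silyloxy ketone by axial hydride delivery to the equatorial alcohol (3R,4R,6S)-3-hydroxy-2,2,6-trimethyl-4-(triethylsilyloxy)cyclohexan-1-one F4. TESOTf and 2,6-lutidine would then give 13.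

**Step 9 (Stille coupling).** Oxidative addition and transmetalation at the doubly flanked, tetrasubstituted vinyl triflate may be too slow, so that protodestannylation or stannane homocoupling takes over. The fallback sets out from 13 and comes back at 20. The dilithium acetylide–alkoxide of 16 (2 equiv n-BuLi, THF, −78 → 0 °C) would be added to ketone 13 to give (2E)-5-[(3R,4R,6S)-1-hydroxy-2,2,6-trimethyl-3,4-bis(triethylsilyloxy)cyclohexyl]-3-methylpent-2-en-4-yn-1-ol F5 (carbinol configuration immaterial). Trans-hydroalumination of the propargylic alkyne with NaAlH2(OCH2CH2OMe)2 (THF, 0 °C) would give (2E,4E)-5-[(3R,4R,6S)-1-hydroxy-2,2,6-trimethyl-3,4-bis(triethylsilyloxy)cyclohexyl]-3-methylpenta-2,4-dien-1-ol F6. PPh3·HBr in MeOH should then ionise the tertiary allylic C6–OH, form the C5=C6 double bond by loss of the only available β-hydrogen (at C5), place phosphorus at the primary terminus and cleave the silyl ethers, giving 20.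

**Step 12 (sulfation).** Site selectivity may be incomplete, with sulfation also at the C2–OH or at both hydroxyls of 20. The fallback sets out from 23 and comes back at 26; it differentiates the two hydroxyls by protecting groups on the neutral C25 aldehyde, where regioisomers can be separated on silica, and makes the sulfated ring from 23 instead of from 24. The C3–OH would be silylated selectively (TESCl, imidazole) to the C3-O-triethylsilyl ether of 23 F7. The hindered C2–OH would be acetylated (Ac2O, DMAP, pyridine) to the C2-O-acetyl C3-O-triethylsilyl derivative of 23 F8. The silyl ether would be removed (AcOH/THF/H2O, rt) to the C2-O-acetate of 23 F9. The only free hydroxyl would then be sulfated (SO3·pyridine) to the pyridinium salt of the C2-O-acetyl C3-O-sulfate of 23 F10. A Wittig reaction with 20 and NaOMe as in step 11 would give the sodium salt of the 2-O-acetate of 27 F11 (acetate on the sulfated ring). On longer stirring in the same methanolic NaOMe, F11 should lose its acetate (Zemplén methanolysis) to give 26, which is protonated to 27 as in step 13.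

## Further compounds

F1 | step 5 | (3S,4R,6S)-3,4-dihydroxy-2,2,6-trimethylcyclohexan-1-one | C[C@H]1C[C@@H](O)[C@@H](O)C(C)(C)C1=O
F2 | step 5 | (3S,4R,6S)-3-hydroxy-2,2,6-trimethyl-4-(triethylsilyloxy)cyclohexan-1-one | C[C@H]1C[C@@H](O[Si](CC)(CC)CC)[C@@H](O)C(C)(C)C1=O
F3 | step 5 | (4R,6S)-2,2,6-trimethyl-4-(triethylsilyloxy)cyclohexane-1,3-dione | C[C@H]1C[C@@H](O[Si](CC)(CC)CC)C(=O)C(C)(C)C1=O
F4 | step 5 | (3R,4R,6S)-3-hydroxy-2,2,6-trimethyl-4-(triethylsilyloxy)cyclohexan-1-one | C[C@H]1C[C@@H](O[Si](CC)(CC)CC)[C@H](O)C(C)(C)C1=O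
F5 | step 9 | (2E)-5-[(3R,4R,6S)-1-hydroxy-2,2,6-trimethyl-3,4-bis(triethylsilyloxy)cyclohexyl]-3-methylpent-2-en-4-yn-1-ol | C[C@H]1C[C@@H](O[Si](CC)(CC)CC)[C@H](O[Si](CC)(CC)CC)C(C)(C)C1(O)C#C/C(C)=C/CO
F6 | step 9 | (2E,4E)-5-[(3R,4R,6S)-1-hydroxy-2,2,6-trimethyl-3,4-bis(triethylsilyloxy)cyclohexyl]-3-methylpenta-2,4-dien-1-ol | C[C@H]1C[C@@H](O[Si](CC)(CC)CC)[C@H](O[Si](CC)(CC)CC)C(C)(C)C1(O)/C=C/C(C)=C/CO
F7 | step 12 | C3-O-triethylsilyl ether of 23 | CC1=C(/C=C/C(C)=C/C=C/C(C)=C/C=C/C=C(C)/C=O)C(C)(C)[C@@H](O)[C@H](O[Si](CC)(CC)CC)C1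
F8 | step 12 | C2-O-acetyl C3-O-triethylsilyl derivative of 23 | CC1=C(/C=C/C(C)=C/C=C/C(C)=C/C=C/C=C(C)/C=O)C(C)(C)[C@@H](OC(C)=O)[C@H](O[Si](CC)(CC)CC)C1
F9 | step 12 | C2-O-acetate of 23 | CC1=C(/C=C/C(C)=C/C=C/C(C)=C/C=C/C=C(C)/C=O)C(C)(C)[C@@H](OC(C)=O)[C@H](O)C1
F10 | step 12 | pyridinium salt of the C2-O-acetyl C3-O-sulfate of 23 | CC1=C(/C=C/C(C)=C/C=C/C(C)=C/C=C/C=C(C)/C=O)C(C)(C)[C@@H](OC(C)=O)[C@H](OS(=O)(=O)[O-])C1.c1cc[nH+]cc1
F11 | step 12 | sodium salt of the 2-O-acetate of 27 | CC1=C(/C=C/C(C)=C/C=C/C(C)=C/C=C/C=C(C)/C=C/C=C(C)/C=C/C2=C(C)C[C@@H](OS(=O)(=O)[O-])[C@H](OC(C)=O)C2(C)C)C(C)(C)[C@@H](O)[C@H](O)C1.[Na+]
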